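**Plan**

1. Numbering: oxolane O1, C2 (C9'), C3 (C8', bears C7'H(OH)Ar), C4 (C8, bears C7H2Ar), C5 (C9). Retrosynthetic cuts, in order: the two O-benzyl groups; the C7'–aryl bond (aryl transfer to a C7' aldehyde); the ring bond C3–C4 together with one C7–H bond (radical hydroalkylation of a styrene by an aldehyde α-carbon); the O1–C2 bond (oxa-Michael addition to acrylonitrile).
2. Forward: 4-O-benzylsinapyl alcohol and acrylonitrile give the linear, achiral allyl ether aldehyde 6. One enantioselective 5-exo radical cyclisation closes the only ring and turns the styrene into the ArCH2 group. The second aryl ring is then added to the aldehyde carbon and the benzyl ethers are removed.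
3. Stereochemistry: C4 (C8) comes from the chiral amine catalyst in the C–C bond formation. C3 (C8') settles trans by enamine equilibration, so cis material converges. C7' comes from the chiral amino alcohol–zinc catalyst in the aryl transfer.
4. Enabling feature: O1 lies between two unsubstituted CH2 groups (C2, C5), and the C3–C4 bond joins a carbon α to an oxygen-bearing carbon (C7', a latent CHO) to a carbon β to an arene (C7H2Ar, a latent styrene terminus). Cutting C3–C4 therefore leaves an ether with no stereocentre.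

Key step: step 4

Remark: sinapyl alcohol (1) and 4-bromo-2,6-dimethoxyphenol (8) are taken as purchased; species bound to a catalyst inside a catalytic cycle (enamines, radicals, zinc–amino alcohol complexes) are regarded as part of the catalyst and carry no number.

**Route**

Step 1
Reactants: 1 sinapyl alcohol
Product: 2 (E)-3-[4-(benzyloxy)-3,5-dimethoxyphenyl]prop-2-en-1-ol
Conditions: BnBr (1.05 equiv), K2CO3, acetone, reflux
Reagents that add atoms: benzyl bromide, BrCc1ccccc1
Why: Williamson etherification in which carbonate deprotonates only the phenol, so the allylic hydroxyl should stay free.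

Step 2
Reactants: 2 (E)-3-[4-(benzyloxy)-3,5-dimethoxyphenyl]prop-2-en-1-ol; 3 acrylonitrile
Product: 4 3-{[(E)-3-(4-(benzyloxy)-3,5-dimethoxyphenyl)prop-2-en-1-yl]oxy}propanenitrile
Conditions: acrylonitrile (3 equiv), Triton B (5 mol%), 1,4-dioxane, rt; AcOH quench
Reagents that add atoms: none
Why: Base-catalysed oxa-Michael addition (cyanoethylation) of the primary allylic alcohol should attach C9', C8' and C7' to O1 as a three-carbon chain.

Step 3
Reactants: 4 3-{[(E)-3-(4-(benzyloxy)-3,5-dimethoxyphenyl)prop-2-en-1-yl]oxy}propanenitrile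
Product: 6 3-{[(E)-3-(4-(benzyloxy)-3,5-dimethoxyphenyl)prop-2-en-1-yl]oxy}propanal, via aldimine 5 (not isolated)
Conditions: DIBAL-H (1.2 equiv), toluene, −78 °C; aq. Rochelle salt, 0 °C
Reagents that add atoms: water, O
Why: Partial hydride reduction of a nitrile should stop at the N-aluminio aldimine at −78 °C, which hydrolyses to the aldehyde on neutral work-up without touching the alkene or the benzyl ether.

Step 4
Reactants: 6 3-{[(E)-3-(4-(benzyloxy)-3,5-dimethoxyphenyl)prop-2-en-1-yl]oxy}propanal
Product: 7 (3R,4R)-4-[4-(benzyloxy)-3,5-dimethoxybenzyl]oxolane-3-carbaldehyde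
Conditions: [Ir(Fmppy)2(dtbbpy)]PF6 (1 mol%), 5-benzyl-2-tert-butyl-3-methylimidazolidin-4-one·TFA (20 mol%; the (2S,5S) or (2R,5R) antipode that gives 3R,4R), 2,4,6-triisopropylbenzenethiol (10 mol%), DME, blue LEDs, 0 °C
Reagents that add atoms: none
Why: The amine condenses with 6 to an enamine, which the excited Ir(III) catalyst oxidises to an electrophilic enaminyl radical at C3 (C8'); this adds to the proximal carbon C4 (C8) of the electron-rich (E)-styrene, the resulting benzylic C7 radical takes a hydrogen atom from the thiol, and the thiyl radical is reduced back by Ir(II), so no reagent is consumed. The closest known reaction type is the intramolecular enantioselective α-alkylation of aldehydes by tethered simple olefins under combined photoredox, enamine and hydrogen-atom-transfer catalysis. The one ring closed is the oxolane, by 5-exo-trig radical C–C bond formation (C3–C4). C4 is set in this bond-forming step by the imidazolidinone, whose benzyl group shields one face of the enaminyl radical, while C3 stays epimerisable through the enamine and should settle trans to the new ArCH2 group, so cis material is funnelled to the trans aldehyde. The step needs 5-exo over 6-endo closure and hydrogen-atom transfer faster than radical oxidation; the benzylic stabilisation of the C7 radical, the electron-rich aryl ring (a matched partner for the electrophilic radical) and the thiol co-catalyst should secure both.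

Step 5
Reactants: 8 4-bromo-2,6-dimethoxyphenol
Product: 9 2-(benzyloxy)-5-bromo-1,3-dimethoxybenzene
Conditions: BnBr (1.1 equiv), K2CO3, DMF, rt
Reagents that add atoms: benzyl bromide, BrCc1ccccc1
Why: Williamson etherification masks the phenol for the organometallic step.

Step 6
Reactants: 7 (3R,4R)-4-[4-(benzyloxy)-3,5-dimethoxybenzyl]oxolane-3-carbaldehyde; 9 2-(benzyloxy)-5-bromo-1,3-dimethoxybenzene
Product: 13 (S)-[4-(benzyloxy)-3,5-dimethoxyphenyl]{(3R,4R)-4-[4-(benzyloxy)-3,5-dimethoxybenzyl]oxolan-3-yl}methanol, via aryllithium 10 (not isolated), via arylzinc chloride 11 (not isolated), via aryl(butyl)zinc 12 (not isolated)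
Conditions: 9 (2 equiv), n-BuLi, t-BuOMe, −78 °C; ZnCl2, to 0 °C; n-BuLi; TEEDA (0.8 equiv), MIB (3-exo-morpholinoisoborneol, 10 mol%; the antipode that delivers aryl to the Re face, expected to be (+)-MIB by analogy with dialkylzinc additions), hexanes; then 7, 0 °C; H2O
Reagents that add atoms: none
Why: Catalytic asymmetric aryl transfer from a mixed aryl(alkyl)zinc to an aldehyde under amino alcohol control should add the aryl group to the Re face of the formyl group and set C7' as S, and the non-basic zinc reagent should leave the epimerisable C3 centre untouched.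

Step 7
Reactants: 13 (S)-[4-(benzyloxy)-3,5-dimethoxyphenyl]{(3R,4R)-4-[4-(benzyloxy)-3,5-dimethoxybenzyl]oxolan-3-yl}methanol
Product: 14 (S)-(4-hydroxy-3,5-dimethoxyphenyl)[(3R,4R)-4-(4-hydroxy-3,5-dimethoxybenzyl)oxolan-3-yl]methanol
Conditions: H2 (1 atm), 10% Pd/C, EtOAc, rt, stopped when both benzyl groups are gone
Reagents that add atoms: none
Why: Pd-catalysed hydrogenolysis should cleave both aryl benzyl ethers under neutral conditions that leave the benzylic C7'–OH and the three stereocentres unchanged.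

**Compound list**

1 | sinapyl alcohol, (E)-4-(3-hydroxyprop-1-en-1-yl)-2,6-dimethoxyphenol | COc1cc(/C=C/CO)cc(OC)c1O | starting material
2 | (E)-3-[4-(benzyloxy)-3,5-dimethoxyphenyl]prop-2-en-1-ol | COc1cc(/C=C/CO)cc(OC)c1OCc1ccccc1 | intermediate
3 | acrylonitrile | C=CC#N | starting material
4 | 3-{[(E)-3-(4-(benzyloxy)-3,5-dimethoxyphenyl)prop-2-en-1-yl]oxy}propanenitrile | COc1cc(/C=C/COCCC#N)cc(OC)c1OCc1ccccc1 | intermediate
5 | 3-{[(E)-3-(4-(benzyloxy)-3,5-dimethoxyphenyl)prop-2-en-1-yl]oxy}propan-1-imine (held as its N-diisobutylaluminium derivative until work-up) | COc1cc(/C=C/COCCC=N)cc(OC)c1OCc1ccccc1 | intermediate (not isolated)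
6 | 3-{[(E)-3-(4-(benzyloxy)-3,5-dimethoxyphenyl)prop-2-en-1-yl]oxy}propanal | COc1cc(/C=C/COCCC=O)cc(OC)c1OCc1ccccc1 | intermediate
7 | (3R,4R)-4-[4-(benzyloxy)-3,5-dimethoxybenzyl]oxolane-3-carbaldehyde | COc1cc(C[C@H]2COC[C@@H]2C=O)cc(OC)c1OCc1ccccc1 | intermediate
8 | 4-bromo-2,6-dimethoxyphenol | COc1cc(Br)cc(OC)c1O | starting material
9 | 2-(benzyloxy)-5-bromo-1,3-dimethoxybenzene | COc1cc(Br)cc(OC)c1OCc1ccccc1 | intermediate
10 | [4-(benzyloxy)-3,5-dimethoxyphenyl]lithium | COc1cc([Li])cc(OC)c1OCc1ccccc1 | intermediate (not isolated)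
11 | [4-(benzyloxy)-3,5-dimethoxyphenyl]zinc chloride | COc1cc([Zn]Cl)cc(OC)c1OCc1ccccc1 | intermediate (not isolated)
12 | [4-(benzyloxy)-3,5-dimethoxyphenyl](butyl)zinc | CCCC[Zn]c1cc(OC)c(OCc2ccccc2)c(OC)c1 | intermediate (not isolated)
13 | (S)-[4-(benzyloxy)-3,5-dimethoxyphenyl]{(3R,4R)-4-[4-(benzyloxy)-3,5-dimethoxybenzyl]oxolan-3-yl}methanol | COc1cc(C[C@H]2COC[C@@H]2[C@H](O)c2cc(OC)c(OCc3ccccc3)c(OC)c2)cc(OC)c1OCc1ccccc1 | intermediate
14 | (S)-(4-hydroxy-3,5-dimethoxyphenyl)[(3R,4R)-4-(4-hydroxy-3,5-dimethoxybenzyl)oxolan-3-yl]methanol | COc1cc(C[C@H]2COC[C@@H]2[C@H](O)c2cc(OC)c(O)c(OC)c2)cc(OC)c1O | target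

**Step count and risks**

Total step count: 7. Longest linear sequence: 6 steps (steps 1, 2, 3, 4, 6, 7, from 1).

Steps most likely to fail:

1. Step 4. The amine catalyst may trigger β-elimination of the allylic alkoxide from the 3-alkoxypropanal (retro-oxa-Michael) faster than the radical cyclisation. The photocatalyst may also isomerise the styrene, the α-radical may be reduced before it cyclises, or facial discrimination at C4 may be poor. Fallback (a two-electron lactone route; sets out from 9, returns at 13): bromine–lithium exchange of 9 (n-BuLi, THF, −78 °C) and DMF should give 4-(benzyloxy)-3,5-dimethoxybenzaldehyde F1. Stobbe condensation of F1 with diethyl succinate (t-BuOK, t-BuOH) should give (E)-4-[4-(benzyloxy)-3,5-dimethoxyphenyl]-3-(ethoxycarbonyl)but-3-enoic acid F2. Rh–bisphospholane asymmetric hydrogenation (the ligand hand that gives R) should give (R)-3-[4-(benzyloxy)-3,5-dimethoxybenzyl]-4-ethoxy-4-oxobutanoic acid F3. Reduction of the ester in the potassium carboxylate with Ca(BH4)2, then acid, should give (R)-4-[4-(benzyloxy)-3,5-dimethoxybenzyl]oxolan-2-one F4. Its lithium enolate (LDA, −78 °C) and F1 should give the trans aldol lactone (3S,4R)-4-[4-(benzyloxy)-3,5-dimethoxybenzyl]-3-{[4-(benzyloxy)-3,5-dimethoxyphenyl](hydroxy)methyl}oxolan-2-one F5 as a mixture of C7' epimers. LiAlH4 should give (2R,3R)-2-[4-(benzyloxy)-3,5-dimethoxybenzyl]-3-{[4-(benzyloxy)-3,5-dimethoxyphenyl](hydroxy)methyl}butane-1,4-diol F6. Tosylation of a primary hydroxyl (TsCl, pyridine) and 5-exo-tet closure by the other primary hydroxyl should give [4-(benzyloxy)-3,5-dimethoxyphenyl]{(3R,4R)-4-[4-(benzyloxy)-3,5-dimethoxybenzyl]oxolan-3-yl}methanol F7 (C7' epimers). F7 is then carried through the ketone F8 to 13 as in the fallback for step 6.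

2. Step 6. Catalyst control at C7' may be eroded by the intrinsic 1,2-induction of the α-branched aldehyde (a mismatched pairing is possible) and by uncatalysed background addition promoted by lithium salts. The C3 centre may also epimerise under the Lewis-acidic, amine-containing conditions. Fallback (the carbinol centre is set by reduction instead of by C–C bond formation; sets out from 7 and 9, returns at 13): uncatalysed addition of the aryllithium from 9 to 7 (THF, −78 °C) should give [4-(benzyloxy)-3,5-dimethoxyphenyl]{(3R,4R)-4-[4-(benzyloxy)-3,5-dimethoxybenzyl]oxolan-3-yl}methanol F7 as a mixture of C7' epimers. Dess–Martin oxidation should give [4-(benzyloxy)-3,5-dimethoxyphenyl]{(3R,4R)-4-[4-(benzyloxy)-3,5-dimethoxybenzyl]oxolan-3-yl}methanone F8. Asymmetric transfer hydrogenation of F8 (RuCl[(S,S)-TsDPEN](p-cymene), HCO2H/Et3N) should give 13, with hydride delivered to the aryl ketone face that leads to the S carbinol.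

3. Step 7. Once the para-phenol is unmasked, the benzylic C7'–O bond becomes prone to hydrogenolysis, so over-reduction to the deoxygenated compound may compete with the second debenzylation. Fallback (debenzylation at the ketone oxidation level; sets out from 13, returns at 14): Dess–Martin oxidation of 13 should give the ketone [4-(benzyloxy)-3,5-dimethoxyphenyl]{(3R,4R)-4-[4-(benzyloxy)-3,5-dimethoxybenzyl]oxolan-3-yl}methanone F8, in which the benzylic position is deactivated. Hydrogenolysis (H2, Pd/C, EtOAc) should then give (4-hydroxy-3,5-dimethoxyphenyl)[(3R,4R)-4-(4-hydroxy-3,5-dimethoxybenzyl)oxolan-3-yl]methanone F9. Asymmetric transfer hydrogenation of F9 (RuCl[(S,S)-TsDPEN](p-cymene), HCO2H/Et3N) should give 14 directly.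

Further compounds

F1 | step 4 | 4-(benzyloxy)-3,5-dimethoxybenzaldehyde | COc1cc(C=O)cc(OC)c1OCc1ccccc1
F2 | step 4 | (E)-4-[4-(benzyloxy)-3,5-dimethoxyphenyl]-3-(ethoxycarbonyl)but-3-enoic acid | CCOC(=O)/C(=C/c1cc(OC)c(OCc2ccccc2)c(OC)c1)CC(=O)O
F3 | step 4 | (R)-3-[4-(benzyloxy)-3,5-dimethoxybenzyl]-4-ethoxy-4-oxobutanoic acid | CCOC(=O)[C@H](Cc1cc(OC)c(OCc2ccccc2)c(OC)c1)CC(=O)O
F4 | step 4 | (R)-4-[4-(benzyloxy)-3,5-dimethoxybenzyl]oxolan-2-one | O=C1C[C@@H](Cc2cc(OC)c(OCc3ccccc3)c(OC)c2)CO1
F5 | step 4 | (3S,4R)-4-[4-(benzyloxy)-3,5-dimethoxybenzyl]-3-{[4-(benzyloxy)-3,5-dimethoxyphenyl](hydroxy)methyl}oxolan-2-one, C7' epimers | COc1cc(C[C@H]2COC(=O)[C@@H]2C(O)c2cc(OC)c(OCc3ccccc3)c(OC)c2)cc(OC)c1OCc1ccccc1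
F6 | step 4 | (2R,3R)-2-[4-(benzyloxy)-3,5-dimethoxybenzyl]-3-{[4-(benzyloxy)-3,5-dimethoxyphenyl](hydroxy)methyl}butane-1,4-diol, C7' epimers | COc1cc(C[C@@H](CO)[C@H](CO)C(O)c2cc(OC)c(OCc3ccccc3)c(OC)c2)cc(OC)c1OCc1ccccc1
F7 | step 6 | [4-(benzyloxy)-3,5-dimethoxyphenyl]{(3R,4R)-4-[4-(benzyloxy)-3,5-dimethoxybenzyl]oxolan-3-yl}methanol, C7' epimers | COc1cc(C[C@H]2COC[C@@H]2C(O)c2cc(OC)c(OCc3ccccc3)c(OC)c2)cc(OC)c1OCc1ccccc1
F8 | step 6 | [4-(benzyloxy)-3,5-dimethoxyphenyl]{(3R,4R)-4-[4-(benzyloxy)-3,5-dimethoxybenzyl]oxolan-3-yl}methanone | COc1cc(C[C@H]2COC[C@@H]2C(=O)c2cc(OC)c(OCc3ccccc3)c(OC)c2)cc(OC)c1OCc1ccccc1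
F9 | step 7 | (4-hydroxy-3,5-dimethoxyphenyl)[(3R,4R)-4-(4-hydroxy-3,5-dimethoxybenzyl)oxolan-3-yl]methanone | COc1cc(C[C@H]2COC[C@@H]2C(=O)c2cc(OC)c(O)c(OC)c2)cc(OC)c1O
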